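**Assumption:** the target is a planar, achiral indole with no stereocentre, so "single enantiomer" requires no stereocontrol. The sulfoxide reagent 8 is used as the racemate, because its sulfur stereocentre is destroyed in step 5.

## Retrosynthetic overview

1. Target 12 ⇒ cut C3–C3a and N1–C2 in one operation: 3,4,5-tribromoaniline 4 plus the C2S2 building block MeS(O)–C≡C–SMe 8 (new aza-interrupted-Pummerer/[3,3] annulation).
2. 4 ⇐ 1,2,3-tribromo-5-nitrobenzene 3 ⇐ 2,6-dibromo-4-nitroaniline 1 (Sandmeyer, then nitro reduction). The C2-symmetric aniline makes both ortho carbons equivalent.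
3. 8 ⇐ bis(methylsulfanyl)ethyne 7 (mono-S-oxidation) ⇐ trichloroethylene 5 via Li2C2 6 and MeSSMe.
4. Ring order: the benzene ring is bought; the pyrrole ring is the only ring formed, in the last step, with both SMe groups already in place.

## Route

**Step 1**
Reactants: 1 2,6-dibromo-4-nitroaniline
Product: 3 1,2,3-tribromo-5-nitrobenzene, via 2,6-dibromo-4-nitrobenzenediazonium hydrogensulfate 2 (not isolated)
Conditions: NaNO2, conc. H2SO4/AcOH, 0–15 °C; then CuBr (cat.), 48% aq. HBr, 0 → 70 °C
Reagents that add atoms: sodium nitrite, [Na+].[O-]N=O (terminal N of 2 only); sulfuric acid, OS(=O)(=O)O (counter-ion of 2 only); hydrogen bromide, Br (the new Br of 3)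
Why: Sandmeyer reaction – the very weakly basic amine is diazotised cleanly by nitrosylsulfuric acid and Cu(I)-mediated bromodediazoniation puts Br exactly where N was, giving the 1,2,3-tribromo pattern; NO2 and Ar–Br are inert and no stereocentre is involved.

**Step 2**
Reactants: 3 1,2,3-tribromo-5-nitrobenzene
Product: 4 3,4,5-tribromoaniline
Conditions: Fe powder, AcOH/EtOH, 80 °C
Reagents that add atoms: none
Why: Béchamp-type dissolving-metal nitro reduction, which is chemoselective for NO2 and does not hydrodehalogenate the three Ar–Br bonds (unlike H2/Pd).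

**Step 3**
Reactants: 5 trichloroethylene
Product: 7 1,2-bis(methylsulfanyl)ethyne, via dilithium acetylide 6 (not isolated)
Conditions: n-BuLi (3 equiv), THF/Et2O, −78 °C → rt; then MeSSMe (2.2 equiv), −78 °C → rt; aq. NH4Cl
Reagents that add atoms: n-butyllithium, [Li]CCCC (Li of 6 only); dimethyl disulfide, CSSC (both MeS groups of 7)
Why: Deprotonation/β-elimination of trichloroethylene to dichloroacetylene and two Li/Cl exchanges give Li2C2 in situ, and each acetylide carbon then attacks the S–S bond of the disulfide (acetylide sulfenylation, SN2 at sulfur).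

**Step 4**
Reactants: 7 1,2-bis(methylsulfanyl)ethyne
Product: 8 1-(methanesulfinyl)-2-(methylsulfanyl)ethyne (racemic at S)
Conditions: mCPBA (1.0 equiv), CH2Cl2, −78 → −20 °C; use fresh
Reagents that add atoms: mCPBA, O=C(OO)c1cccc(Cl)c1 (sulfoxide O)
Why: Electrophilic sulfide-to-sulfoxide oxidation by a peracid; 7 is symmetric so only one constitutional product can form, and after the first oxidation the remaining sulfur is conjugated to an electron-poor sulfinyl alkyne and is deactivated, so the reaction stops at the mono-oxide.

**Step 5**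
Reactants: 4 3,4,5-tribromoaniline; 8 1-(methanesulfinyl)-2-(methylsulfanyl)ethyne
Product: 12 4,5,6-tribromo-2,3-bis(methylsulfanyl)-1H-indole, via methyl[(methylsulfanyl)ethynyl][(trifluoromethanesulfonyl)oxy]sulfonium trifluoromethanesulfonate 9 (not isolated), via methyl[(methylsulfanyl)ethynyl][(3,4,5-tribromophenyl)amino]sulfonium trifluoromethanesulfonate 10 (not isolated), via [2-(6-amino-2,3,4-tribromophenyl)-2-(methylsulfanyl)ethenylidene](methyl)sulfonium trifluoromethanesulfonate 11 (not isolated)
Conditions: 8 (1.3 equiv), Tf2O (1.3 equiv), 2-chloropyridine (3 equiv), CH2Cl2, −78 °C, 15 min; then 4, −78 → 0 °C; aq. NaHCO3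
Reagents that add atoms: trifluoromethanesulfonic anhydride, O=S(=O)(OS(=O)(=O)C(F)(F)F)C(F)(F)F (triflyl/triflate of 9–11 only; 12 takes all its heavy atoms from 4 and 8)
Why: Proposed new method: an aza-interrupted-Pummerer/[3,3] indole annulation – Tf2O converts the sulfoxide of 8 into the S(IV) electrophile 9, the aniline nitrogen attacks sulfur to give azasulfonium 10, whose weak N–S+ bond and C(ortho)=C(ipso)–N–S–C≡C array drive a charge-accelerated [3,3]-sigmatropic shift that forms C3–C3a at either of the two equivalent ortho carbons and, after rearomatisation, unmasks the thioketene-type thionium 11, which the free NH2 captures at the sp carbon (N1–C2) before loss of H+ gives the aromatic indole with both SMe groups already at the correct oxidation level and no regiochemical ambiguity; electron-poor anilines are the favoured substrates of azasulfonium rearrangements and Ar–Br is inert; the closest known reaction types are the Gassman indole synthesis (azasulfonium ylide [2,3]-shift) and the interrupted-Pummerer/[3,3] benzofuran annulation of phenols with ketene dithioacetal monoxides or alkynyl sulfoxides, whereas a primary aniline with a 1-sulfinyl-2-sulfanyl alkyne giving a 2,3-bis(sulfanyl)indole has not been shown.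

## Compound list

1 | 2,6-dibromo-4-nitroaniline | Nc1c(Br)cc(cc1Br)[N+](=O)[O-] | starting material
2 | 2,6-dibromo-4-nitrobenzenediazonium hydrogensulfate | N#[N+]c1c(Br)cc(cc1Br)[N+](=O)[O-].OS(=O)(=O)[O-] | intermediate
3 | 1,2,3-tribromo-5-nitrobenzene | [O-][N+](=O)c1cc(Br)c(Br)c(Br)c1 | intermediate
4 | 3,4,5-tribromoaniline | Nc1cc(Br)c(Br)c(Br)c1 | intermediate
5 | trichloroethylene | ClC=C(Cl)Cl | starting material
6 | dilithium acetylide | [Li]C#C[Li] | intermediate
7 | 1,2-bis(methylsulfanyl)ethyne | CSC#CSC | intermediate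
8 | 1-(methanesulfinyl)-2-(methylsulfanyl)ethyne (racemic at S) | CS(=O)C#CSC | intermediate
9 | methyl[(methylsulfanyl)ethynyl][(trifluoromethanesulfonyl)oxy]sulfonium trifluoromethanesulfonate | C[S+](OS(=O)(=O)C(F)(F)F)C#CSC.[O-]S(=O)(=O)C(F)(F)F | intermediate
10 | methyl[(methylsulfanyl)ethynyl][(3,4,5-tribromophenyl)amino]sulfonium trifluoromethanesulfonate | C[S+](Nc1cc(Br)c(Br)c(Br)c1)C#CSC.[O-]S(=O)(=O)C(F)(F)F | intermediate
11 | [2-(6-amino-2,3,4-tribromophenyl)-2-(methylsulfanyl)ethenylidene](methyl)sulfonium trifluoromethanesulfonate | Nc1cc(Br)c(Br)c(Br)c1C(SC)=C=[S+]C.[O-]S(=O)(=O)C(F)(F)F | intermediate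
12 | 4,5,6-tribromo-2,3-bis(methylsulfanyl)-1H-indole | CSc1[nH]c2cc(Br)c(Br)c(Br)c2c1SC | target

## Summary

Total step count: 5.
Longest linear sequence: 3 steps (1 → 3 → 4 → 12; the reagent branch 5 → 7 → 8 → 12 is also 3).

## Three steps most likely to fail, with fallbacks

**Step 5 (the proposed new annulation).** Risks are N-attack at the alkyne carbon instead of sulfur, N-triflylation, or a sluggish [3,3] shift next to the flanking bromine. The fallback uses known chemistry, sets out from 4 and comes back at 12: a Gassman indole synthesis followed by C2-sulfenylation. Compound 4 is N-chlorinated (t-BuOCl, CH2Cl2, −65 °C) to N-chloro-3,4,5-tribromoaniline F1. Addition of (methylsulfanyl)acetaldehyde dimethyl acetal gives (2,2-dimethoxyethyl)(methyl)[(3,4,5-tribromophenyl)amino]sulfonium chloride F2. Et3N forms the ylide, whose [2,3]-shift and rearomatisation give racemic 3,4,5-tribromo-2-[2,2-dimethoxy-1-(methylsulfanyl)ethyl]aniline F3. Aqueous HCl/Et2O closes the ring with loss of methanol to 4,5,6-tribromo-3-(methylsulfanyl)-1H-indole F4. MeSCl (from MeSSMe/SO2Cl2, CH2Cl2, −78 → 23 °C) attacks C3 to give 4,5,6-tribromo-3,3-bis(methylsulfanyl)-3H-indole F5, and a 1,2-sulfanyl shift with tautomerisation delivers 12.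

**Step 4 (mono-oxidation and handling of the push–pull alkynyl sulfoxide 8).** Risks are over-oxidation, alkyne oxidation, or decomposition of 8. The fallback sets out from 7 (together with 4) and comes back at 12, with the oxidising equivalent delivered by a Corey–Kim-type sulfide activation instead of an isolated sulfoxide. Compound 7 and N-chlorosuccinimide (CH2Cl2, −40 °C) give (2,5-dioxopyrrolidin-1-yl)(methyl)[(methylsulfanyl)ethynyl]sulfonium chloride F6. Compound 4 displaces succinimide to give methyl[(methylsulfanyl)ethynyl][(3,4,5-tribromophenyl)amino]sulfonium chloride F7, the chloride analogue of 10. F7 then follows the step-5 pathway ([3,3] shift, N–C2 closure, loss of HCl) to 12. Formation of azasulfonium salts from sulfide/NCS and anilines is established; the rearrangement that follows is the same unproven one as in step 5.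

**Step 3 (Li2C2 generation and double sulfenylation).** Risks are heterogeneous, incomplete bis-sulfenylation and thiolate addition to the product. The fallback sets out from 5 and comes back at 7, with the polarity reversed (sulfur nucleophile, carbon electrophile). Compound 5 with NaSMe (2 equiv, EtOH, 60 °C, elimination–addition via chloroalkynes) gives 1-chloro-1,2-bis(methylsulfanyl)ethene F8 as an E/Z mixture. Dehydrochlorination with LDA (THF, −78 → 0 °C) gives 7.

## Further compounds

F1 | step 5 | N-chloro-3,4,5-tribromoaniline | ClNc1cc(Br)c(Br)c(Br)c1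
F2 | step 5 | (2,2-dimethoxyethyl)(methyl)[(3,4,5-tribromophenyl)amino]sulfonium chloride | C[S+](CC(OC)OC)Nc1cc(Br)c(Br)c(Br)c1.[Cl-]
F3 | step 5 | 3,4,5-tribromo-2-[2,2-dimethoxy-1-(methylsulfanyl)ethyl]aniline (racemic) | Nc1cc(Br)c(Br)c(Br)c1C(SC)C(OC)OC
F4 | step 5 | 4,5,6-tribromo-3-(methylsulfanyl)-1H-indole | CSc1c[nH]c2cc(Br)c(Br)c(Br)c12
F5 | step 5 | 4,5,6-tribromo-3,3-bis(methylsulfanyl)-3H-indole | CSC1(SC)C=Nc2cc(Br)c(Br)c(Br)c12
F6 | step 4 | (2,5-dioxopyrrolidin-1-yl)(methyl)[(methylsulfanyl)ethynyl]sulfonium chloride | C[S+](C#CSC)N1C(=O)CCC1=O.[Cl-]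
F7 | step 4 | methyl[(methylsulfanyl)ethynyl][(3,4,5-tribromophenyl)amino]sulfonium chloride | C[S+](Nc1cc(Br)c(Br)c(Br)c1)C#CSC.[Cl-]
F8 | step 3 | 1-chloro-1,2-bis(methylsulfanyl)ethene (E/Z mixture) | CSC=C(Cl)SC
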